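Slowness is best counted: how many half-lives of the starting material does a flask get before it is read?

| setting | zeta | gamma | maple | cedar |
|---|---|---|---|---|
| starting material | 0.67 M | 1.5 M | 1.0 M | 1.0 M |
| temperature | 29 °C | 37 °C | 40 °C | 25 °C |
| remark | run made earlier | run made earlier |  |  |
| time |  |  | 3.0 min | 1.5 min |
- zeta (time / min: target / %, starting material / %): 0.250: 0.5, 88.6; 0.500: 2.6, 78.3; 1.00: 7.4, 61.0; 1.50: 13.8, 47.8; 2.50: 24.3, 28.2; 3.00: 29.0, 22.2
- gamma (time / s: target / %, starting material / %): 20.0: 4.7, 70.1; 40.0: 13.5, 47.6; 50.0: 17.1, 39.2; 80.0: 26.4, 22.7; 90.0: 27.8, 17.5; 120: 31.5, 10.4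

(standard deviation of a reading: 0.3 percentage points)

* the flask that ends with the higher amount of target, in percent of the starting material charged, or "neither" when 2 percentage points or less lies between them (maple / cedar / neither)
* final target, as a percentage of the starting material charged, in maple
* final target, as a percentage of the starting material charged, in cedar

Two chemists argue over these runs. Both read the fall of c(starting material) as first order, with 0.503 min⁻¹ in zeta and 1.14 min⁻¹ in gamma. Taking ln k as straight in temperature and setting the charge aside, they get 1.56 min⁻¹ for maple and 0.334 min⁻¹ for cedar. Time divided by half-life then gives 6.74 for maple and 0.722 for cedar; this count of elapsed half-lives is the clock. The readings reach 2.18 in zeta and 3.30 in gamma.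

Cedar's clock is shorter than zeta's reach, and it matches zeta at 0.995 min, where target reads 7.4 %. Neither chemist disputes that figure. Maple's clock runs past both runs, and there they part.

The first chemist, who made the forecast, leaves a slow loss of target open and still reads a level from gamma: “Its late rate suggests a plateau near 37%”. The forecast says maple, with 37 % in maple and 7 % in cedar.

The second chemist compares equal clocks. With starting material at 22.2 % zeta reads 29.0 % of target, while gamma, hotter, at 22.7 % reads 26.4 %. That gap of 2.6 percentage points is wider than the scatter of 0.3 points. So the second chemist expects maple, hotter than gamma, to end below gamma's last 31.5 %, and commits to no closer figure.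

The flasks give maple, with 25.1 % in maple and 7.25 % in cedar, so the forecast stands 12 points high on maple.

    starting material → intermediate (k = 0.0222 s⁻¹, Ea = 74.0 kJ mol⁻¹)
    intermediate ⇌ target (K = 2.80, k = 0.0306 s⁻¹, Ea = 89.0 kJ mol⁻¹, ΔH = −90.0 kJ mol⁻¹)
    intermediate ⇌ isomer of the product (K = 21.0, k = 0.0106 s⁻¹, Ea = 75.0 kJ mol⁻¹, ΔH = 22.0 kJ mol⁻¹)
    target → over-reaction product (k = 0.00487 s⁻¹, Ea = 82.0 kJ mol⁻¹)
    starting material + intermediate → side product (k = 0.00809 L mol⁻¹ s⁻¹, Ea = 64.0 kJ mol⁻¹)
    (constants at 40 °C)

The clock of maple implies 0.936 % of starting material left, and 1.44 % stood there. Maple left until 5.0 min has a clock of 11.3, which implies 0.0410 % of starting material, and that flask held 0.0939 % of it beside 13.6 % of target. The first chemist's figure stands on the shorter clock of cedar, where 7 % was forecast and 7.25 % came. In maple, starting material passed into intermediate with a half-life of 0.52 min, and target had reached 31.2 % at 1.50 min. With starting material down to 1.44 %, target was made at 0.0667 of the rate it was used, its half-life towards over-reaction product being 2.4 min, and it stood at 25.1 % at 3.00 min.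

The readings come from a simulation for substances that don't exist; scatter was added.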